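Ring numbering used throughout: C1 (carries =CH2), C2=C3, C4 (CMe2), C5 (CH–O), C6, C7, C8(Me)=C9, C10, C11.
Enabling feature: in the 11-membered ring the C5 carbinol is flanked by quaternary C4, and C4 is bonded to the C2=C3 unsaturation. With C2–C3 written as an alkyne, C5(OH)–C4Me2–C3≡C2 is a homopropargylic alcohol, the product pattern of a 3,3-dimethylallenyl metal (metal on C2) adding to a C5 aldehyde.
Cuts, in order: the acyl–O bond at C5; C2=C3 back to C2≡C3; the ring bond C4–C5; then, in the open chain, C1–C2 (Sonogashira), C6–C7 (Johnson–Claisen) and C8–C9 (Grignard).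
Forward: pent-4-yn-1-ol is grown into the linear iodo-dienal C5–C11/C1. The C2–C4 unit is coupled on and its tertiary alcohol becomes the chloride. The only ring is then closed at C4–C5, the ring alkyne is taken to the E-alkene, and the vanilloyl group is attached last.
Stereochemistry: C5 (R) comes from the chiral chromium ligand in the ring closure, C8=C9 (E) from the chair transition state of the Claisen step, and C2=C3 (E) from trans-hydrostannation followed by retentive protodestannation.

Key step: step 8

Assumption: the sense of induction of the carbazole ligand towards a tertiary allenylchromium cannot be predicted with certainty, so the (S,S) form is written and its mirror image (from D-valinol) is used instead if a Mosher ester analysis of the ring-closure product shows the S carbinol; the ligand is a known compound made separately from carbazole and valinol and is treated as a catalyst component, not counted in the steps.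

Step 1
Reactants: 1 pent-4-yn-1-ol
Product: 2 4-iodopent-4-en-1-ol
Conditions: NaI, TMSCl, H2O, MeCN, rt
Reagents that add atoms: sodium iodide, [Na+].[I-]
Why: Markovnikov hydroiodination of a terminal alkyne, in which HI released in the flask protonates the terminal carbon and iodide is taken up at the internal carbon, should give the 2-iodo-1-alkene, and any silylated hydroxyl is freed on aqueous work-up.

Step 2
Reactants: 2 4-iodopent-4-en-1-ol
Product: 3 4-iodopent-4-enal
Conditions: TEMPO (10 mol %), PhI(OAc)2, CH2Cl2, rt
Reagents that add atoms: none
Why: The oxoammonium (TEMPO/PhI(OAc)2) oxidation of a primary alcohol stops at the aldehyde under near-neutral conditions that leave the alkenyl iodide untouched.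

Step 3
Reactants: 3 4-iodopent-4-enal; 4 isopropenylmagnesium bromide
Product: 5 (±)-6-iodo-2-methylhepta-1,6-dien-3-ol
Conditions: THF, −78 to −20 °C; aq NH4Cl
Reagents that add atoms: none
Why: Grignard 1,2-addition to the aldehyde forms C8–C9 at a temperature where iodine–magnesium exchange at the alkenyl iodide is slow, and the racemic carbinol centre does not matter because the next step erases it.

Step 4
Reactants: 5 (±)-6-iodo-2-methylhepta-1,6-dien-3-ol; 6 triethyl orthoacetate
Product: 8 ethyl (4E)-8-iodo-4-methylnona-4,8-dienoate, via mixed ketene acetal 7 (not isolated)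
Conditions: EtCO2H (10 mol %), neat 6, 140 °C, EtOH distilled off
Reagents that add atoms: none
Why: In this Johnson–Claisen rearrangement, acid-catalysed exchange and loss of ethanol give 7, whose chair transition state keeps the iodoalkenyl chain equatorial to avoid a 1,3-diaxial clash with the ethoxy group, so C6–C7 forms and C8=C9 should emerge as the E-trisubstituted alkene.

Step 5
Reactants: 8 ethyl (4E)-8-iodo-4-methylnona-4,8-dienoate
Product: 9 (4E)-8-iodo-4-methylnona-4,8-dienal
Conditions: iBu2AlH (1.05 equiv), CH2Cl2, −78 °C; MeOH, then aq potassium sodium tartrate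
Reagents that add atoms: none
Why: Partial ester reduction with one equivalent of iBu2AlH at −78 °C is a standard way to stop at the aldehyde oxidation level, and the alkenyl iodide and both alkenes are inert to it.

Step 6
Reactants: 9 (4E)-8-iodo-4-methylnona-4,8-dienal; 10 2-methylbut-3-yn-2-ol
Product: 11 (4E)-11-hydroxy-4,11-dimethyl-8-methylidenedodec-4-en-9-ynal
Conditions: PdCl2(PPh3)2 (3 mol %), CuI (6 mol %), Et3N, THF, rt
Reagents that add atoms: none
Why: Sonogashira coupling of an unhindered 2-iodo-1-alkene proceeds at room temperature, forms C1–C2, and with a tertiary amine as base leaves the aldehyde and the free tertiary alcohol alone.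

Step 7
Reactants: 11 (4E)-11-hydroxy-4,11-dimethyl-8-methylidenedodec-4-en-9-ynal
Product: 12 (4E)-11-chloro-4,11-dimethyl-8-methylidenedodec-4-en-9-ynal
Conditions: 1-chloro-N,N,2-trimethylprop-1-en-1-amine (1.2 equiv), CH2Cl2, 0 °C to rt; short pad of deactivated silica, used at once
Reagents that add atoms: 1-chloro-N,N,2-trimethylprop-1-en-1-amine, CC(C)=C(Cl)N(C)C
Why: Neutral deoxychlorination with an α-chloroenamine activates the tertiary hydroxyl and delivers chloride to the propargylic carbon C4 while the reagent ends as a neutral amide, so neither acid nor base is present to harm the aldehyde, the C8=C9 alkene or the enyne.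

Step 8
Reactants: 12 (4E)-11-chloro-4,11-dimethyl-8-methylidenedodec-4-en-9-ynal
Product: 15 (1R,8E)-2,2,9-trimethyl-5-methylidenecycloundec-8-en-3-yn-1-ol, via allenylchromium species 13 (not isolated), via trimethylsilyl ether 14 (not isolated)
Conditions: CrCl2 (20 mol %), (S,S)-1,8-bis(4-isopropyl-4,5-dihydrooxazol-2-yl)-3,6-diphenyl-9H-carbazole (22 mol %), iPr2NEt (60 mol %), Mn powder (3 equiv), TMSCl (2 equiv), THF, rt, 12 added by syringe pump over 12 h (final about 3 mM); then 1 M aq HCl, THF, 0 °C
Reagents that add atoms: none
Why: Divalent chromium, regenerated by manganese, reduces the C4–Cl bond of 12 in two one-electron steps, and the propargyl/allenyl chromium pair settles as 13 with the metal on C2, because a trivalent chromium centre carrying the tridentate ligand finds no room on fully substituted C4. The C5 aldehyde then binds to chromium and C4 is transferred through a closed six-centre SE2′ transition state (Cr, C2, C3, C4, C5, O), after which TMSCl releases the catalyst from the alkoxide as 14; the closest known reaction types are the catalytic asymmetric Nozaki–Hiyama–Kishi propargylation of aldehydes with propargylic halides and the chromium-mediated macrocyclisation of formyl-bearing allylic halides. The one ring formed is the 11-membered carbocycle, closed 11-exo-trig at the carbonyl group (the oxygen stays outside) with the C2≡C3 triple bond ending inside the ring, where four collinear atoms are still tolerable. The only new stereocentre, C5, is controlled by the C2-symmetric bis(oxazolinyl)carbazole ligand, which shields one aldehyde face so that C4 arrives on the Si face and gives R. The step needs attack through C4 rather than C2 (homopropargylic, not allenic, carbinol) and ring closure rather than oligomerisation: the first is secured by the gem-dimethyl group that fixes chromium on C2 and by the strain of the alternative 9-membered ring with an exocyclic allene, the second by slow addition into a dilute catalyst solution. Because chromium sits on an sp2 carbon it cannot migrate across the C1 methylidene group as an allylic metal would, so no pentadienyl-type isomers are expected.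

Step 9
Reactants: 15 (1R,8E)-2,2,9-trimethyl-5-methylidenecycloundec-8-en-3-yn-1-ol
Product: 16 (1R,3Z,8E)-2,2,9-trimethyl-5-methylidene-3-(tributylstannyl)cycloundeca-3,8-dien-1-ol
Conditions: [Cp*RuCl]4 (2.5 mol %), Bu3SnH (1.1 equiv, slow addition), CH2Cl2, rt
Reagents that add atoms: tributyltin hydride, CCCC[SnH](CCCC)CCCC
Why: In the ruthenium-catalysed trans-hydrostannation a hydrogen bond from the C5 hydroxyl to the chloride on ruthenium draws the catalyst to C2≡C3 and H and Sn add to opposite sides, so C1 and C4 end up trans with tin expected on C3, and any C2-stannyl regioisomer would converge in the next step.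

Step 10
Reactants: 16 (1R,3Z,8E)-2,2,9-trimethyl-5-methylidene-3-(tributylstannyl)cycloundeca-3,8-dien-1-ol
Product: 17 (1R,3E,8E)-2,2,9-trimethyl-5-methylidenecycloundeca-3,8-dien-1-ol
Conditions: Cu(O2PPh2) (1.5 equiv), wet DMF, rt
Reagents that add atoms: none
Why: In this copper-mediated protodestannation, tin is exchanged for monovalent copper (driven by phosphinate binding to tin) and then for a proton with retention of alkene geometry, without the free acid that could isomerise the C1/C2=C3 diene.

Step 11
Reactants: 18 vanillic acid (4-hydroxy-3-methoxybenzoic acid)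
Product: 20 4-[(tert-butyldimethylsilyl)oxy]-3-methoxybenzoic acid, via bis-silyl derivative 19 (not isolated)
Conditions: TBSCl (2.5 equiv), imidazole, DMF, rt; then AcOH–THF–H2O, rt
Reagents that add atoms: tert-butyldimethylsilyl chloride, CC(C)(C)[Si](C)(C)Cl
Why: Standard silyl protection covers both acidic groups, and the much more labile silyl ester of 19 is then hydrolysed selectively, leaving the phenol masked as its TBS ether.

Step 12
Reactants: 17 (1R,3E,8E)-2,2,9-trimethyl-5-methylidenecycloundeca-3,8-dien-1-ol; 20 4-[(tert-butyldimethylsilyl)oxy]-3-methoxybenzoic acid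
Product: 22 (1R,3E,8E)-2,2,9-trimethyl-5-methylidenecycloundeca-3,8-dien-1-yl 4-[(tert-butyldimethylsilyl)oxy]-3-methoxybenzoate, via acid chloride 21 (not isolated)
Conditions: 20, 1-chloro-N,N,2-trimethylprop-1-en-1-amine, CH2Cl2, 0 °C to rt; then 17, DMAP, Et3N, CH2Cl2, 40 °C
Reagents that add atoms: none
Why: DMAP-catalysed acylation with 21, generated under neutral conditions so that the aryl silyl ether survives, is forceful enough for the neopentyl-type secondary alcohol and takes place at oxygen, so C5 keeps its configuration.

Step 13
Reactants: 22 (1R,3E,8E)-2,2,9-trimethyl-5-methylidenecycloundeca-3,8-dien-1-yl 4-[(tert-butyldimethylsilyl)oxy]-3-methoxybenzoate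
Product: 23 (1R,3E,8E)-2,2,9-trimethyl-5-methylidenecycloundeca-3,8-dien-1-yl 4-hydroxy-3-methoxybenzoate (CNP0416843.1)
Conditions: Bu4NF, AcOH, THF, 0 °C
Reagents that add atoms: none
Why: Fluoride-mediated desilylation cleaves the aryl silyl ether para to the ester quickly under buffered conditions that leave the hindered benzoate, the diene and C5 untouched.

Compound list
1 | pent-4-yn-1-ol | C#CCCCO | starting material
2 | 4-iodopent-4-en-1-ol | C=C(I)CCCO | intermediate
3 | 4-iodopent-4-enal | C=C(I)CCC=O | intermediate
4 | isopropenylmagnesium bromide | CC(=C)[Mg]Br | starting material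
5 | (±)-6-iodo-2-methylhepta-1,6-dien-3-ol | C=C(I)CCC(O)C(C)=C | intermediate
6 | triethyl orthoacetate | CC(OCC)(OCC)OCC | starting material
7 | 3-[(1-ethoxyethenyl)oxy]-6-iodo-2-methylhepta-1,6-diene (mixed ketene acetal, not isolated) | C=C(OCC)OC(CCC(I)=C)C(C)=C | intermediate
8 | ethyl (4E)-8-iodo-4-methylnona-4,8-dienoate | CCOC(=O)CC/C(C)=C/CCC(I)=C | intermediate
9 | (4E)-8-iodo-4-methylnona-4,8-dienal | O=CCC/C(C)=C/CCC(I)=C | intermediate
10 | 2-methylbut-3-yn-2-ol | CC(C)(O)C#C | starting material
11 | (4E)-11-hydroxy-4,11-dimethyl-8-methylidenedodec-4-en-9-ynal | O=CCC/C(C)=C/CCC(=C)C#CC(C)(C)O | intermediate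
12 | (4E)-11-chloro-4,11-dimethyl-8-methylidenedodec-4-en-9-ynal | O=CCC/C(C)=C/CCC(=C)C#CC(C)(C)Cl | intermediate
13 | allenylchromium species with trivalent chromium on C2, ligand sphere drawn as two chlorides (not isolated) | CC(C)=C=C([Cr](Cl)Cl)C(=C)CC/C=C(\C)CCC=O | intermediate
14 | trimethylsilyl ether of 15 (not isolated) | C=C1C#CC(C)(C)[C@H](O[Si](C)(C)C)CC/C(C)=C/CC1 | intermediate
15 | (1R,8E)-2,2,9-trimethyl-5-methylidenecycloundec-8-en-3-yn-1-ol | C=C1C#CC(C)(C)[C@H](O)CC/C(C)=C/CC1 | intermediate
16 | (1R,3Z,8E)-2,2,9-trimethyl-5-methylidene-3-(tributylstannyl)cycloundeca-3,8-dien-1-ol | C=C1/C=C(\[Sn](CCCC)(CCCC)CCCC)C(C)(C)[C@H](O)CC/C(C)=C/CC1 | intermediate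
17 | (1R,3E,8E)-2,2,9-trimethyl-5-methylidenecycloundeca-3,8-dien-1-ol | C=C1/C=C/C(C)(C)[C@H](O)CC/C(C)=C/CC1 | intermediate
18 | vanillic acid | COc1cc(ccc1O)C(=O)O | starting material
19 | tert-butyldimethylsilyl 4-[(tert-butyldimethylsilyl)oxy]-3-methoxybenzoate (not isolated) | COc1cc(ccc1O[Si](C)(C)C(C)(C)C)C(=O)O[Si](C)(C)C(C)(C)C | intermediate
20 | 4-[(tert-butyldimethylsilyl)oxy]-3-methoxybenzoic acid | COc1cc(ccc1O[Si](C)(C)C(C)(C)C)C(=O)O | intermediate
21 | 4-[(tert-butyldimethylsilyl)oxy]-3-methoxybenzoyl chloride (not isolated) | COc1cc(ccc1O[Si](C)(C)C(C)(C)C)C(Cl)=O | intermediate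
22 | (1R,3E,8E)-2,2,9-trimethyl-5-methylidenecycloundeca-3,8-dien-1-yl 4-[(tert-butyldimethylsilyl)oxy]-3-methoxybenzoate | C=C1/C=C/C(C)(C)[C@H](OC(=O)c2ccc(O[Si](C)(C)C(C)(C)C)c(OC)c2)CC/C(C)=C/CC1 | intermediate
23 | (1R,3E,8E)-2,2,9-trimethyl-5-methylidenecycloundeca-3,8-dien-1-yl 4-hydroxy-3-methoxybenzoate | C=C1/C=C/C(C)(C)[C@H](OC(=O)c2ccc(O)c(OC)c2)CC/C(C)=C/CC1 | target

Total step count: 13. Longest linear sequence: 12 steps (steps 1–10, 12 and 13); step 11 is a one-step side branch.

Steps most likely to fail

Step 8. The ligand may discriminate poorly between the aldehyde faces when the nucleophile is a bulky tertiary allenylchromium. Catalyst turnover may also be too slow at high dilution, so that oligomerisation or protonation of the organochromium competes. The fallback separates ring closure from stereocontrol. Setting out from 12, the ring is closed without ligand by slow addition into an excess of CrCl2 in THF, which should give the racemic carbinol F1. Dess–Martin oxidation then gives the ring ketone F2, which has no hydrogen on C4 and therefore cannot slip into an allenyl ketone. A Corey–Bakshi–Shibata reduction follows, with (S)-1-methyl-3,3-diphenyltetrahydro-1H,3H-pyrrolo[1,2-c][1,3,2]oxazaborole and catecholborane in toluene at −78 °C. In it quaternary C4 acts as the large and C6 as the small substituent, which should set C5 as R and bring the route back at 15.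

Step 7. The activated tertiary alcohol may ionise and then lose a methyl proton, or chloride may be captured at C2 instead of C4. The fallback never replaces the C4–O bond by a halide. Setting out from 11, the tertiary hydroxyl is benzoylated (BzCl, DMAP, Et3N, CH2Cl2) to the propargylic benzoate F3. Umpolung with catalytic Pd(PPh3)4 (zerovalent palladium) and Et2Zn in THF under slow addition then closes the same C4–C5 bond to the racemic carbinol F1. The oxidation and oxazaborolidine reduction described above, through the ring ketone F2, lead back to 15.

Step 9. The ruthenium catalyst may fail to engage an alkyne that is flanked by quaternary C4 and conjugated to the C1 methylidene group, or the hydride may add across the enyne in a 1,4 sense. The fallback delivers the hydride source from a tether. Setting out from 15, the hydroxyl is silylated with 1,1,3,3-tetramethyldisilazane to the hydrosilyl ether F4. [Cp*Ru(MeCN)3]PF6 in CH2Cl2 then effects an intramolecular 6-endo-dig trans-hydrosilylation to the oxasilacycle F5, with silicon on C2 and C1 trans to C4. Bu4NF in THF removes silicon with retention and comes back to the route at 17, bypassing 16.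

Further compounds
F1 | step 8 | (±)-(8E)-2,2,9-trimethyl-5-methylidenecycloundec-8-en-3-yn-1-ol | C=C1C#CC(C)(C)C(O)CC/C(C)=C/CC1
F2 | step 8 | (8E)-2,2,9-trimethyl-5-methylidenecycloundec-8-en-3-yn-1-one | C=C1C#CC(C)(C)C(=O)CC/C(C)=C/CC1
F3 | step 7 | (8E)-2,9-dimethyl-5-methylidene-12-oxododec-8-en-3-yn-2-yl benzoate | O=CCC/C(C)=C/CCC(=C)C#CC(C)(C)OC(=O)c1ccccc1
F4 | step 9 | {[(1R,8E)-2,2,9-trimethyl-5-methylidenecycloundec-8-en-3-yn-1-yl]oxy}dimethylsilane | C=C1C#CC(C)(C)[C@H](O[SiH](C)C)CC/C(C)=C/CC1
F5 | step 9 | six-membered oxasilacycle O–SiMe2–C2=C3–C4–C5 bridging the 11-membered ring (silicon on C2, C5 R, C2=C3 E within the large ring) | C=C1CC/C=C(\C)CC[C@H]2O[Si](C)(C)/C1=C\C2(C)C
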